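The target is an unsymmetrical C6–C6 biaryl of two 7,8,4'-trihydroxyflavan-3,4-diols, (2R,3R,4R) and (2R,3R,4S). Everything rests on opening ring C at O1–C2: the ring-A phenol attacks the benzylic carbon of a cis C2–C3 epoxide (6-endo, inversion), which in one operation closes the pyran and writes the 2,3-cis relationship; it exploits the aryl-activated C2 lying between O1 and ring B. The precursor is an open-chain threo epoxy carbinol from hydroxyl-directed epoxidation of a (Z)-allylic alcohol; its C4 epimer (oxidation, chelate reduction) serves the second unit. A 4'-pivalate restrains ionisation. Suzuki–Miyaura coupling of the two 6-bromoflavans and deprotection complete the route.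

Key step: step 8

Remark: flavan numbering is used for all intermediates (O1, C2, C3, C4 in ring C; C5 to C8 in ring A; primed positions in ring B); "the (4S) unit" and "the (4R) unit" name the two halves.
Assumption: (R)-BINOL is taken to direct the alkynyl group to the Re face of aldehyde 4, as it does with simple benzaldehydes; the configuration of 8 would be confirmed on its Mosher esters and the antipodal ligand used otherwise.
Assumption: 1 and 5 are bought.

Step 1
Reactants: 1 2,3,4-trihydroxybenzaldehyde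
Product: 2 4-hydroxy-2,2-diphenyl-1,3-benzodioxole-5-carbaldehyde
Conditions: Ph2CCl2 (1.2 equiv), Ph2O, 170 °C, N2 stream
Reagents that add atoms: dichlorodiphenylmethane, ClC(Cl)(c1ccccc1)c1ccccc1
Why: Ketalisation of a catechol with a gem-dichloride; the 2-OH is locked in the hydrogen bond to the formyl group, so the 3,4-diol pair closes the five-membered ketal and the future O1 phenol stays free.

Step 2
Reactants: 2 4-hydroxy-2,2-diphenyl-1,3-benzodioxole-5-carbaldehyde
Product: 3 7-bromo-4-hydroxy-2,2-diphenyl-1,3-benzodioxole-5-carbaldehyde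
Conditions: NBS (1.05 equiv), MeCN, 0 °C
Reagents that add atoms: N-bromosuccinimide, O=C1CCC(=O)N1Br
Why: Electrophilic aromatic bromination goes para to the free phenol, ortho to a ketal oxygen and meta to the aldehyde, the only activated open position and the future flavan C6.

Step 3
Reactants: 3 7-bromo-4-hydroxy-2,2-diphenyl-1,3-benzodioxole-5-carbaldehyde
Product: 4 7-bromo-2,2-diphenyl-4-(triisopropylsilyloxy)-1,3-benzodioxole-5-carbaldehyde
Conditions: TIPSOTf, 2,6-lutidine, CH2Cl2, 0 °C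
Reagents that add atoms: triisopropylsilyl triflate, CC(C)[Si](C(C)C)(C(C)C)OS(=O)(=O)C(F)(F)F
Why: O-Silylation with the silyl triflate masks the hindered future O1 phenol through the organozinc, peracid, oxidation and hydride steps and is removed later by fluoride; the bulky group resists migration to a neighbouring alkoxide.

Step 4
Reactants: 5 4-ethynylphenol
Product: 6 4-ethynylphenyl pivalate
Conditions: PivCl, Et3N, DMAP (cat.), CH2Cl2, 0 °C
Reagents that add atoms: pivaloyl chloride, CC(C)(C)C(=O)Cl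
Why: O-Acylation; the hindered ester survives the later zinc, hydride and fluoride steps and makes ring B a much weaker donor than an ether would, which the key step needs.

Step 5
Reactants: 4 7-bromo-2,2-diphenyl-4-(triisopropylsilyloxy)-1,3-benzodioxole-5-carbaldehyde and 6 4-ethynylphenyl pivalate
Product: 8 4-[(3R)-3-(7-bromo-2,2-diphenyl-4-triisopropylsilyloxy-1,3-benzodioxol-5-yl)-3-hydroxyprop-1-ynyl]phenyl pivalate, via alkynylzinc 7 (not isolated)
Conditions: 6 (2 equiv), Et2Zn, toluene, 110 °C; then (R)-BINOL (40 mol%), Ti(OiPr)4, CH2Cl2, rt; then 4, rt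
Reagents that add atoms: none
Why: Catalytic asymmetric alkynylzinc addition to an aryl aldehyde with the BINOL–Ti(OiPr)4 system; Re-face delivery sets the carbinol centre, (R) here because ring A outranks the alkynyl group, and this centre is the later C4.

Step 6
Reactants: 8 4-[(3R)-3-(7-bromo-2,2-diphenyl-4-triisopropylsilyloxy-1,3-benzodioxol-5-yl)-3-hydroxyprop-1-ynyl]phenyl pivalate
Product: 9 4-[(1Z,3R)-3-(7-bromo-2,2-diphenyl-4-triisopropylsilyloxy-1,3-benzodioxol-5-yl)-3-hydroxyprop-1-enyl]phenyl pivalate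
Conditions: H2 (1 atm), Pd/CaCO3 poisoned with Pb(OAc)2, quinoline, EtOAc, rt
Reagents that add atoms: none
Why: Lindlar-type semihydrogenation adds H2 syn and should stop at the (Z)-alkene; aryl bromide, ketal and ester are not expected to react over the poisoned catalyst.

Step 7
Reactants: 9 4-[(1Z,3R)-3-(7-bromo-2,2-diphenyl-4-triisopropylsilyloxy-1,3-benzodioxol-5-yl)-3-hydroxyprop-1-enyl]phenyl pivalate
Product: 10 4-[(2S,3R)-3-[(S)-(7-bromo-2,2-diphenyl-4-triisopropylsilyloxy-1,3-benzodioxol-5-yl)(hydroxy)methyl]oxiran-2-yl]phenyl pivalate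
Conditions: mCPBA, NaHCO3, CH2Cl2, 0 °C
Reagents that add atoms: meta-chloroperoxybenzoic acid, OOC(=O)c1cccc(Cl)c1
Why: Hydroxyl-directed Prilezhaev epoxidation: A1,3 strain from the (Z)-aryl group holds the carbinol hydrogen in the alkene plane and the hydrogen-bonded peracid attacks the OH face, so C2 (S) and C3 (R) are set threo to C4, and the pivalate-deactivated aryl epoxide should survive the buffered medium.

Step 8
Reactants: 10 4-[(2S,3R)-3-[(S)-(7-bromo-2,2-diphenyl-4-triisopropylsilyloxy-1,3-benzodioxol-5-yl)(hydroxy)methyl]oxiran-2-yl]phenyl pivalate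
Product: 12 (2R,3R,4S)-6-bromo-7,8-(diphenylmethylenedioxy)-4'-pivaloyloxyflavan-3,4-diol, via epoxy phenol 11 (not isolated)
Conditions: Bu4NF, AcOH (1:1.5), THF, 0 °C; aqueous wash; crude 11, CSA (10 mol%), CH2Cl2, −20 to 0 °C; Et3N quench
Reagents that add atoms: none
Why: Fluoride removes the silyl group and the freed ring-A phenol oxygen O1 attacks the acid-activated epoxide at the benzylic carbon C2, anti to the breaking C2–O bond (borderline SN2 opening of an aryl epoxide). The closest known reaction type is the acid-catalysed endo phenol–epoxide cyclisation of aryl epoxides used for flavan-3-ols, together with the C3-selective opening of 3-aryl-2,3-epoxy alcohols. Ring C closes in the 6-endo-tet mode. C2 becomes (R) by inversion of the (S) epoxide carbon, C3 keeps the epoxide oxygen as the (R) 3-OH and C4 (S) is untouched, so the cis-epoxide becomes the 2,3-cis and the threo carbinol the 3,4-trans relationship. The step needs endo over 5-exo attack and inversion over ionisation: the aryl group activates C2, the C4 carbinol deactivates and shields C3, and the 4'-pivaloyloxy group keeps the benzylic carbon from forming a free cation, while catalytic acid at low temperature should leave the ortho-hydroxybenzylic C4–OH un-ionised.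

Step 9
Reactants: 10 4-[(2S,3R)-3-[(S)-(7-bromo-2,2-diphenyl-4-triisopropylsilyloxy-1,3-benzodioxol-5-yl)(hydroxy)methyl]oxiran-2-yl]phenyl pivalate
Product: 13 4-[(2S,3S)-3-(7-bromo-2,2-diphenyl-4-triisopropylsilyloxy-1,3-benzodioxole-5-carbonyl)oxiran-2-yl]phenyl pivalate
Conditions: Dess–Martin periodinane, NaHCO3, CH2Cl2, 0 °C to rt
Reagents that add atoms: none
Why: Dess–Martin oxidation erases only the C4 centre; the two epoxide carbons keep their configuration (the descriptor at C3 changes by priority only) and no base is present to epimerise the cis-epoxy ketone.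

Step 10
Reactants: 13 4-[(2S,3S)-3-(7-bromo-2,2-diphenyl-4-triisopropylsilyloxy-1,3-benzodioxole-5-carbonyl)oxiran-2-yl]phenyl pivalate
Product: 14 4-[(2S,3R)-3-[(R)-(7-bromo-2,2-diphenyl-4-triisopropylsilyloxy-1,3-benzodioxol-5-yl)(hydroxy)methyl]oxiran-2-yl]phenyl pivalate
Conditions: Zn(BH4)2, Et2O, −40 °C
Reagents that add atoms: none
Why: Chelation-controlled reduction of an α,β-epoxy ketone: zinc bridges the carbonyl and epoxide oxygens and hydride adds to the face away from the epoxide carbon C2, which should give the erythro carbinol, C4 (R).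

Step 11
Reactants: 14 4-[(2S,3R)-3-[(R)-(7-bromo-2,2-diphenyl-4-triisopropylsilyloxy-1,3-benzodioxol-5-yl)(hydroxy)methyl]oxiran-2-yl]phenyl pivalate
Product: 16 (2R,3R,4R)-6-bromo-7,8-(diphenylmethylenedioxy)-4'-pivaloyloxyflavan-3,4-diol, via epoxy phenol 15 (not isolated)
Conditions: Bu4NF, AcOH (1:1.5), THF, 0 °C; aqueous wash; crude 15, CSA (10 mol%), CH2Cl2, −20 to 0 °C; Et3N quench
Reagents that add atoms: none
Why: Same desilylation and 6-endo-tet phenol–epoxide closure as in step 8; inversion at C2 gives the all-cis (2R,3R,4R) diol, the closure being at most slowed by the syn arrangement of the C2 aryl group and the C4 hydroxyl.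

Step 12
Reactants: 12 (2R,3R,4S)-6-bromo-7,8-(diphenylmethylenedioxy)-4'-pivaloyloxyflavan-3,4-diol and 16 (2R,3R,4R)-6-bromo-7,8-(diphenylmethylenedioxy)-4'-pivaloyloxyflavan-3,4-diol
Product: 18 C6–C6 biflavan bis-ketal bis-pivalate [(2R,3R,4R) unit joined to (2R,3R,4S) unit], via boronate 17 (not isolated)
Conditions: 12, B2pin2, Pd(dppf)Cl2 (5 mol%), KOAc, dioxane, 85 °C; then 16, Pd(OAc)2/SPhos, K3PO4, H2O, 60 °C
Reagents that add atoms: none
Why: Miyaura borylation followed in the same flask by Suzuki–Miyaura coupling joins the two C6 carbons; free secondary alcohols, ketals and hindered aryl pivalates should tolerate the weakly basic medium, and each aryl has only one ortho substituent at the coupling site, so no stable atropisomers arise.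

Step 13
Reactants: 18 C6–C6 biflavan bis-ketal bis-pivalate [(2R,3R,4R) unit joined to (2R,3R,4S) unit]
Product: 20 (2R,3R,4R)-2-(4-hydroxyphenyl)-6-[(2R,3R,4S)-3,4,7,8-tetrahydroxy-2-(4-hydroxyphenyl)chroman-6-yl]chroman-3,4,7,8-tetrol, via bis-ketal 19 (not isolated)
Conditions: NaOMe (3 equiv), MeOH/THF, 0 °C to rt, Ar; AcOH (3 equiv), evaporation; then H2 (1 atm), Pd(OH)2/C, THF/EtOAc, rt, work-up under Ar
Reagents that add atoms: none
Why: Methanolysis frees the two 4'-phenols while the catechols are still masked, then neutral hydrogenolysis cleaves the doubly benzylic ketal C–O bonds, which should go much faster than the secondary benzylic C4–OH and C2–O1 bonds; the aprotic solvent avoids acid-catalysed exchange at C4.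

Compound list
1 | 2,3,4-trihydroxybenzaldehyde | O=Cc1ccc(O)c(O)c1O | starting material
2 | 4-hydroxy-2,2-diphenyl-1,3-benzodioxole-5-carbaldehyde | O=Cc1ccc2OC(c3ccccc3)(c3ccccc3)Oc2c1O | intermediate
3 | 7-bromo-4-hydroxy-2,2-diphenyl-1,3-benzodioxole-5-carbaldehyde | O=Cc1cc(Br)c2OC(c3ccccc3)(c3ccccc3)Oc2c1O | intermediate
4 | 7-bromo-2,2-diphenyl-4-(triisopropylsilyloxy)-1,3-benzodioxole-5-carbaldehyde | O=Cc1cc(Br)c2OC(c3ccccc3)(c3ccccc3)Oc2c1O[Si](C(C)C)(C(C)C)C(C)C | intermediate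
5 | 4-ethynylphenol | C#Cc1ccc(O)cc1 | starting material
6 | 4-ethynylphenyl pivalate | C#Cc1ccc(OC(=O)C(C)(C)C)cc1 | intermediate
7 | ethyl{[4-(pivaloyloxy)phenyl]ethynyl}zinc (not isolated) | CC[Zn]C#Cc1ccc(OC(=O)C(C)(C)C)cc1 | intermediate
8 | (R)-propargylic alcohol: 4-[(3R)-3-(7-bromo-2,2-diphenyl-4-triisopropylsilyloxy-1,3-benzodioxol-5-yl)-3-hydroxyprop-1-ynyl]phenyl pivalate | CC(C)[Si](C(C)C)(C(C)C)Oc1c2OC(c3ccccc3)(c3ccccc3)Oc2c(Br)cc1[C@H](O)C#Cc1ccc(OC(=O)C(C)(C)C)cc1 | intermediate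
9 | (Z)-allylic alcohol: 4-[(1Z,3R)-3-(7-bromo-2,2-diphenyl-4-triisopropylsilyloxy-1,3-benzodioxol-5-yl)-3-hydroxyprop-1-enyl]phenyl pivalate | CC(C)[Si](C(C)C)(C(C)C)Oc1c2OC(c3ccccc3)(c3ccccc3)Oc2c(Br)cc1[C@H](O)/C=C\c1ccc(OC(=O)C(C)(C)C)cc1 | intermediate
10 | threo cis-epoxy carbinol: 4-[(2S,3R)-3-[(S)-(7-bromo-2,2-diphenyl-4-triisopropylsilyloxy-1,3-benzodioxol-5-yl)(hydroxy)methyl]oxiran-2-yl]phenyl pivalate | CC(C)[Si](C(C)C)(C(C)C)Oc1c2OC(c3ccccc3)(c3ccccc3)Oc2c(Br)cc1[C@H](O)[C@H]4O[C@H]4c5ccc(OC(=O)C(C)(C)C)cc5 | intermediate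
11 | threo epoxy phenol: 4-[(2S,3R)-3-[(S)-(7-bromo-4-hydroxy-2,2-diphenyl-1,3-benzodioxol-5-yl)(hydroxy)methyl]oxiran-2-yl]phenyl pivalate (not isolated) | Oc1c2OC(c3ccccc3)(c3ccccc3)Oc2c(Br)cc1[C@H](O)[C@H]4O[C@H]4c5ccc(OC(=O)C(C)(C)C)cc5 | intermediate
12 | (2R,3R,4S)-6-bromo-7,8-(diphenylmethylenedioxy)-4'-pivaloyloxyflavan-3,4-diol (2,3-cis-3,4-trans) | Brc1cc2c(c3OC(c4ccccc4)(c4ccccc4)Oc13)O[C@H](c1ccc(OC(=O)C(C)(C)C)cc1)[C@H](O)[C@H]2O | intermediate
13 | cis-epoxy ketone: 4-[(2S,3S)-3-(7-bromo-2,2-diphenyl-4-triisopropylsilyloxy-1,3-benzodioxole-5-carbonyl)oxiran-2-yl]phenyl pivalate | CC(C)[Si](C(C)C)(C(C)C)Oc1c2OC(c3ccccc3)(c3ccccc3)Oc2c(Br)cc1C(=O)[C@H]4O[C@H]4c5ccc(OC(=O)C(C)(C)C)cc5 | intermediate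
14 | erythro cis-epoxy carbinol: 4-[(2S,3R)-3-[(R)-(7-bromo-2,2-diphenyl-4-triisopropylsilyloxy-1,3-benzodioxol-5-yl)(hydroxy)methyl]oxiran-2-yl]phenyl pivalate | CC(C)[Si](C(C)C)(C(C)C)Oc1c2OC(c3ccccc3)(c3ccccc3)Oc2c(Br)cc1[C@@H](O)[C@H]4O[C@H]4c5ccc(OC(=O)C(C)(C)C)cc5 | intermediate
15 | erythro epoxy phenol: 4-[(2S,3R)-3-[(R)-(7-bromo-4-hydroxy-2,2-diphenyl-1,3-benzodioxol-5-yl)(hydroxy)methyl]oxiran-2-yl]phenyl pivalate (not isolated) | Oc1c2OC(c3ccccc3)(c3ccccc3)Oc2c(Br)cc1[C@@H](O)[C@H]4O[C@H]4c5ccc(OC(=O)C(C)(C)C)cc5 | intermediate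
16 | (2R,3R,4R)-6-bromo-7,8-(diphenylmethylenedioxy)-4'-pivaloyloxyflavan-3,4-diol (all-cis) | Brc1cc2c(c3OC(c4ccccc4)(c4ccccc4)Oc13)O[C@H](c1ccc(OC(=O)C(C)(C)C)cc1)[C@H](O)[C@@H]2O | intermediate
17 | (2R,3R,4S)-7,8-(diphenylmethylenedioxy)-4'-pivaloyloxy-6-(pinacolatoboryl)flavan-3,4-diol (not isolated) | CC1(C)OB(OC1(C)C)c1cc2c(c3OC(c4ccccc4)(c4ccccc4)Oc13)O[C@H](c1ccc(OC(=O)C(C)(C)C)cc1)[C@H](O)[C@H]2O | intermediate
18 | C6–C6 biflavan, (2R,3R,4R) unit joined to (2R,3R,4S) unit, both 7,8-diphenylmethylene ketals and 4'-pivalates | c1(-c5cc6c(c7OC(c8ccccc8)(c8ccccc8)Oc57)O[C@H](c5ccc(OC(=O)C(C)(C)C)cc5)[C@H](O)[C@H]6O)cc2c(c3OC(c4ccccc4)(c4ccccc4)Oc13)O[C@H](c1ccc(OC(=O)C(C)(C)C)cc1)[C@H](O)[C@@H]2O | intermediate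
19 | the same biflavan with free 4'-phenols and both ketals in place (not isolated) | c1(-c5cc6c(c7OC(c8ccccc8)(c8ccccc8)Oc57)O[C@H](c5ccc(O)cc5)[C@H](O)[C@H]6O)cc2c(c3OC(c4ccccc4)(c4ccccc4)Oc13)O[C@H](c1ccc(O)cc1)[C@H](O)[C@@H]2O | intermediate
20 | (2R,3R,4R)-2-(4-hydroxyphenyl)-6-[(2R,3R,4S)-3,4,7,8-tetrahydroxy-2-(4-hydroxyphenyl)chroman-6-yl]chroman-3,4,7,8-tetrol | Oc1ccc([C@H]2Oc3c(cc(-c4cc5c(c(O)c4O)O[C@H](c4ccc(O)cc4)[C@H](O)[C@H]5O)c(O)c3O)[C@@H](O)[C@H]2O)cc1 | target

Total step count: 13. Longest linear sequence: 11 steps (1, 2, 3, 5, 6, 7, 9, 10, 11, 12, 13, from compound 1).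

Steps most likely to fail

Step 8 (and step 11, which uses the same chemistry). What may go wrong: ionisation of the benzylic epoxide carbon before the phenol arrives, which would erode the 2,3-cis relationship; attack at C3 in the 5-exo mode; or ionisation of the ortho-hydroxybenzylic C4 carbinol. Fallback: ring C is closed at the ketone oxidation level, where no carbinol can ionise. It sets out from 13. Bu4NF/AcOH in THF frees the phenol of the cis-epoxy ketone, 4-[(2S,3S)-3-(7-bromo-4-hydroxy-2,2-diphenyl-1,3-benzodioxole-5-carbonyl)oxiran-2-yl]phenyl pivalate F1, which is not isolated. O1 then attacks the β-carbon with inversion (the ring closure of the Algar–Flynn–Oyamada sequence) to give the 2,3-cis-dihydroflavonol (2R,3S)-6-bromo-7,8-(diphenylmethylenedioxy)-3-hydroxy-4'-pivaloyloxyflavan-4-one F2. Hydroxyl-directed reduction with Me4NBH(OAc)3 in MeCN/AcOH at −20 °C delivers hydride from the face of the 3-OH and should give the 3,4-trans diol, rejoining the route at 12.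

Step 12. What may go wrong: protodeboronation of the electron-rich boronate, slow oxidative addition next to the ketal oxygen, or hydrolysis of the pivalates in warm base followed by C2 epimerisation through a ring-B quinone methide. Fallback: the biaryl bond is made before ring C exists. It sets out from 14. Miyaura borylation (B2pin2, Pd(dppf)Cl2, KOAc, dioxane) should give the erythro epoxy carbinol pinacol boronate F3. Suzuki–Miyaura coupling of F3 with bromide 10 (Pd(OAc)2/SPhos, K3PO4) should give the biaryl bis(epoxy carbinol) F4, in which both phenols are still silylated. Bu4NF/AcOH then frees the bis-phenol F5 (not isolated) and CSA closes both pyran rings as in steps 8 and 11, rejoining the route at 18.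

Step 5. What may go wrong: poor facial selectivity next to the bulky ortho-silyloxy group, or migration of the silyl group to the new zinc alkoxide. Fallback: C4 is set by ketone reduction instead of C–C bond formation. It sets out from 6 and 4. LiN(SiMe3)2 in THF at −78 °C converts 6 into the lithium acetylide F6, which adds to 4 to give the racemic propargylic carbinol F7. MnO2 in CH2Cl2 gives the ynone F8. Corey–Bakshi–Shibata reduction ((S)-2-methyl-CBS-oxazaborolidine, catecholborane, toluene, −78 °C), with the ortho-substituted aryl as the large and the alkynyl as the small group, should give the (R)-carbinol, rejoining the route at 8.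

Further compounds
F1 | step 8 | 4-[(2S,3S)-3-(7-bromo-4-hydroxy-2,2-diphenyl-1,3-benzodioxole-5-carbonyl)oxiran-2-yl]phenyl pivalate | Oc1c2OC(c3ccccc3)(c3ccccc3)Oc2c(Br)cc1C(=O)[C@H]4O[C@H]4c5ccc(OC(=O)C(C)(C)C)cc5
F2 | step 8 | (2R,3S)-6-bromo-7,8-(diphenylmethylenedioxy)-3-hydroxy-4'-pivaloyloxyflavan-4-one | Brc1cc2c(c3OC(c4ccccc4)(c4ccccc4)Oc13)O[C@H](c1ccc(OC(=O)C(C)(C)C)cc1)[C@H](O)C2=O
F3 | step 12 | pinacol boronate of 14 (Bpin in place of Br) | CC(C)[Si](C(C)C)(C(C)C)Oc1c2OC(c3ccccc3)(c3ccccc3)Oc2c(B3OC(C)(C)C(C)(C)O3)cc1[C@@H](O)[C@H]4O[C@H]4c5ccc(OC(=O)C(C)(C)C)cc5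
F4 | step 12 | biaryl bis(epoxy carbinol), erythro half joined to threo half, both phenols as triisopropylsilyl ethers | CC(C)[Si](C(C)C)(C(C)C)Oc1c2OC(c3ccccc3)(c3ccccc3)Oc2c(cc1[C@@H](O)[C@H]4O[C@H]4c5ccc(OC(=O)C(C)(C)C)cc5)-c1cc([C@H](O)[C@H]4O[C@H]4c5ccc(OC(=O)C(C)(C)C)cc5)c(O[Si](C(C)C)(C(C)C)C(C)C)c2OC(c3ccccc3)(c3ccccc3)Oc12
F5 | step 12 | biaryl bis(epoxy carbinol) with both phenols free | Oc1c2OC(c3ccccc3)(c3ccccc3)Oc2c(cc1[C@@H](O)[C@H]4O[C@H]4c5ccc(OC(=O)C(C)(C)C)cc5)-c1cc([C@H](O)[C@H]4O[C@H]4c5ccc(OC(=O)C(C)(C)C)cc5)c(O)c2OC(c3ccccc3)(c3ccccc3)Oc12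
F6 | step 5 | lithium [4-(pivaloyloxy)phenyl]acetylide | [Li]C#Cc1ccc(OC(=O)C(C)(C)C)cc1
F7 | step 5 | racemic 4-[3-(7-bromo-2,2-diphenyl-4-triisopropylsilyloxy-1,3-benzodioxol-5-yl)-3-hydroxyprop-1-ynyl]phenyl pivalate | CC(C)[Si](C(C)C)(C(C)C)Oc1c2OC(c3ccccc3)(c3ccccc3)Oc2c(Br)cc1C(O)C#Cc1ccc(OC(=O)C(C)(C)C)cc1
F8 | step 5 | 4-[3-(7-bromo-2,2-diphenyl-4-triisopropylsilyloxy-1,3-benzodioxol-5-yl)-3-oxoprop-1-ynyl]phenyl pivalate | CC(C)[Si](C(C)C)(C(C)C)Oc1c2OC(c3ccccc3)(c3ccccc3)Oc2c(Br)cc1C(=O)C#Cc1ccc(OC(=O)C(C)(C)C)cc1
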